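The route cuts the side chain between C12 and C13 (labdane numbering). C12 ends the two-carbon tether on C9 of the trans-decalin (ring B), and C13 is the lone acyclic, methyl-bearing stereocentre, 1,3 to the C15 oxygen. The key step hydroborates a C9-vinyl decalin at C12 and couples the B-alkyl-9-BBN with (Z)-crotyl chloride under copper/chiral bisphosphine catalysis. One operation forms C12–C13, sets C13 by catalyst control and leaves C14=C15 as a vinyl group, the masked C15 alcohol, so the C18 senecioate can already be in place. The vinyl decalin comes from an epoxide-initiated tricyclization of a Sharpless-derived epoxy farnesylacetate, whose δ-lactone carbonyl is later expelled as CO2.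

Key step: step 11

Assumption: labdane numbering is used throughout (C17 = CH3 on C8, C18 = CH2O on C4, C19 = CH3 on C4, C20 = CH3 on C10, C16 = CH3 on C13); read from the SMILES, the target is the ent-labdane (4S,5S,8S,9S,10R,13S) with C18 equatorial (trans to C20).

Step 1
Reactants: 1 (2E,6E)-farnesyl bromide; 2 tert-butyl acetate
Product: 3 tert-butyl (4E,8E)-5,9,13-trimethyltetradeca-4,8,12-trienoate
Conditions: LDA, 2, THF, −78 °C; then 1, DMPU, −78 → −20 °C
Reagents that add atoms: none
Why: SN2 alkylation of the lithium ester enolate at the primary allylic bromide keeps both E-alkenes and adds the two carbons that become C12 and the later-expelled carboxyl carbon.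

Step 2
Reactants: 3 tert-butyl (4E,8E)-5,9,13-trimethyltetradeca-4,8,12-trienoate
Product: 4 tert-butyl (4E,8E,12E)-14-hydroxy-5,9,13-trimethyltetradeca-4,8,12-trienoate
Conditions: SeO2 (cat.), t-BuOOH, salicylic acid (cat.), CH2Cl2, 0 °C → rt, stopped at partial conversion
Reagents that add atoms: selenium dioxide, O=[Se]=O (catalytic oxygen carrier); tert-butyl hydroperoxide, CC(C)(C)OO (terminal oxidant)
Why: Sharpless catalytic SeO2 allylic oxidation (ene reaction, then [2,3]-shift) attacks the most electron-rich terminal trisubstituted alkene and oxidises its E-methyl group, giving the (E)-allylic alcohol.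

Step 3
Reactants: 4 tert-butyl (4E,8E,12E)-14-hydroxy-5,9,13-trimethyltetradeca-4,8,12-trienoate
Product: 5 tert-butyl (4E,8E)-11-[(2R,3R)-3-(hydroxymethyl)-3-methyloxiran-2-yl]-5,9-dimethylundeca-4,8-dienoate
Conditions: Ti(Oi-Pr)4, D-(−)-diethyl tartrate, t-BuOOH, 4 Å MS, CH2Cl2, −20 °C
Reagents that add atoms: tert-butyl hydroperoxide, CC(C)(C)OO
Why: Sharpless asymmetric epoxidation of the (E)-2-methyl allylic alcohol, in which D-(−)-tartrate selects the face that gives the (2R,3R)-epoxide (reagent control) and the isolated trisubstituted alkenes stay untouched.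

Step 4
Reactants: 5 tert-butyl (4E,8E)-11-[(2R,3R)-3-(hydroxymethyl)-3-methyloxiran-2-yl]-5,9-dimethylundeca-4,8-dienoate
Product: 6 ent-3,18-dihydroxy-14,15,16-trinorlabdan-13,8-olide, (3R,4S,5S,8S,9S,10R), a trans-decalin fused to a δ-lactone with 3-OH and C18H2OH equatorial
Conditions: MeAlCl2 (3 equiv), CH2Cl2, −78 → −40 °C; then 1 M HCl
Reagents that add atoms: none
Why: Lewis-acid epoxide-initiated cation–olefin tricyclization (Stork–Eschenmoser chair–chair folding) in which the first MeAlCl2 turns 18-OH into its aluminium alkoxide, C5 attacks C4 with inversion so that the (E)-CH2O group ends equatorial, the retained C3–O centre fixes the absolute sense, anti additions across the two E-alkenes set C5/C10 (trans fusion) and C9/C8, and the ester carbonyl traps the C8 cation with loss of isobutene to give the trans-fused δ-lactone.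

Step 5
Reactants: 6 ent-3,18-dihydroxy-14,15,16-trinorlabdan-13,8-olide
Product: 7 cyclic 3,18-thionocarbonate of 6 (1,3-dioxane-2-thione spanning O3 and O18)
Conditions: 1,1'-thiocarbonyldiimidazole, DMAP (cat.), PhMe, 90 °C
Reagents that add atoms: 1,1'-thiocarbonyldiimidazole, S=C(n1ccnc1)n1ccnc1
Why: Cyclic thionocarbonate formation from the 1,3-diol (equatorial 3-OH and equatorial CH2OH on adjacent carbons close a six-membered ring), with the lactone inert.

Step 6
Reactants: 7 cyclic 3,18-thionocarbonate of 6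
Product: 9 (4S,5S,8S,9S,10R)-8,18-dihydroxy-14,15,16-trinorlabdan-13-oic acid, via S-tributylstannyl thiocarbonate 8 (not isolated)
Conditions: Bu3SnH, AIBN (cat.), PhMe, 110 °C; then LiOH, THF/H2O, 50 °C; 1 M HCl to pH 4–5, 0 °C, used directly
Reagents that add atoms: water (aqueous LiOH), O
Why: Barton–McCombie deoxygenation of a cyclic thionocarbonate, in which the tin-radical adduct fragments towards the more stable secondary C3 radical and not the primary C18 radical, hydrogen transfer gives C3H2, and the hydroxide work-up frees 18-OH and opens the δ-lactone to the carboxylate.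

Step 7
Reactants: 9 (4S,5S,8S,9S,10R)-8,18-dihydroxy-14,15,16-trinorlabdan-13-oic acid
Product: 10 (4S,5S,8S,9S,10R)-13,14,15,16-tetranorlabd-11-ene-8,18-diol (C9-vinyl decalin diol)
Conditions: [Ir(dF(CF3)ppy)2(dtbbpy)]PF6 (cat.), Co(dmgH)2(py)Cl (cat.), Cs2CO3 (cat.), DME/H2O, blue LEDs, rt
Reagents that add atoms: none
Why: Photoredox/cobaloxime dehydrogenative decarboxyolefination, in which carboxylate oxidation and CO2 loss give the primary C12 radical that cobalt converts into the terminal C11=C12 alkene with release of H2, and, since the acid is never activated, the tertiary 8-OH cannot relactonize or close an ether.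

Step 8
Reactants: 10 (4S,5S,8S,9S,10R)-13,14,15,16-tetranorlabd-11-ene-8,18-diol; 11 3-methylbut-2-enoic acid (senecioic acid)
Product: 12 (4S,5S,8S,9S,10R)-8-hydroxy-13,14,15,16-tetranorlabd-11-en-18-yl 3-methylbut-2-enoate
Conditions: DCC, DMAP (cat.), CH2Cl2, 0 °C → rt
Reagents that add atoms: none
Why: Steglich esterification, in which only the primary (neopentyl) 18-OH is acylated and the tertiary 8-OH is inert.

Step 9
Reactants: 13 but-2-yn-1-ol
Product: 14 (Z)-but-2-en-1-ol
Conditions: H2 (1 atm), Lindlar catalyst, quinoline, Et2O, rt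
Reagents that add atoms: none
Why: Lindlar semihydrogenation, syn addition of H2 on the catalyst surface gives the (Z)-alkene.

Step 10
Reactants: 14 (Z)-but-2-en-1-ol
Product: 15 (Z)-1-chlorobut-2-ene
Conditions: NCS, Me2S, CH2Cl2, −20 → 0 °C; used as a solution
Reagents that add atoms: N-chlorosuccinimide, O=C1CCC(=O)N1Cl
Why: Corey–Kim-type chlorination, SN2 displacement of the alkoxysulfonium by chloride at the primary carbon without allylic transposition or Z→E isomerisation.

Step 11
Reactants: 12 (4S,5S,8S,9S,10R)-8-hydroxy-13,14,15,16-tetranorlabd-11-en-18-yl 3-methylbut-2-enoate; 15 (Z)-1-chlorobut-2-ene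
Product: 17 (4S,5S,8S,9S,10R,13S)-8-hydroxylabd-14-en-18-yl 3-methylbut-2-enoate, via B-alkyl-9-BBN 16 (not isolated)
Conditions: 9-BBN dimer (0.6 equiv), THF, 50 °C; then CuOTf·(toluene)0.5 (10 mol%), DTBM-SEGPHOS (10 mol%), EtOK (1.2 equiv), 15 (1.5 equiv), 1,4-dioxane, 15 °C
Reagents that add atoms: none
Why: 9-BBN adds to the C9-vinyl group at its terminal carbon, so boron sits on C12; ethoxide converts the borane into a borate that hands the primary alkyl group to the copper(I)–bisphosphine complex, and the alkylcopper attacks (Z)-crotyl chloride at its methyl-bearing γ-carbon (SN2′ through a σ-allyl copper(III) species, then reductive elimination), which forms C12–C13. The closest known reaction type is the copper-catalysed enantioselective γ-selective allyl–alkyl coupling of alkyl-9-BBN reagents with (Z)-allylic chlorides. No ring is closed. The new stereocentre C13 is controlled by the chiral bisphosphine on copper, which selects one enantioface of the Z-alkene; the sense of induction cannot be derived here, so the ligand antipode that gives (13S) on a model alkylborane is used, and since C13 lies four bonds from the nearest ring stereocentre (C9) no match/mismatch effect is expected. The step needs γ- over α-substitution and chemoselectivity for the alkylborane: the Z geometry and the bulky ligand favour the branched product, while the β,β-disubstituted senecioate and the hindered tertiary 8-OH (slow towards 9-BBN, at most an internal alkoxide on boron) should be spectators. The vinyl group left on C13 is the masked C15 alcohol.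

Step 12
Reactants: 17 (4S,5S,8S,9S,10R,13S)-8-hydroxylabd-14-en-18-yl 3-methylbut-2-enoate
Product: 19 (4S,5S,8S,9S,10R,13S)-8,15-dihydroxylabdan-18-yl 3-methylbut-2-enoate, via B-alkyl-9-BBN 18 (not isolated)
Conditions: 9-BBN, THF, rt; then 30% H2O2, aq. NaOAc, 0 °C → rt
Reagents that add atoms: hydrogen peroxide, OO
Why: Anti-Markovnikov hydroboration–oxidation, in which 9-BBN selects the monosubstituted C14=C15 alkene over the trisubstituted conjugated senecioate alkene and the weakly basic peroxide oxidation leaves the ester and C13 untouched.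

Step 13
Reactants: 19 (4S,5S,8S,9S,10R,13S)-8,15-dihydroxylabdan-18-yl 3-methylbut-2-enoate; 20 Meldrum's acid (2,2-dimethyl-1,3-dioxane-4,6-dione)
Product: 21 (4S,5S,8S,9S,10R,13S)-15-[(carboxyacetyl)oxy]-8-hydroxylabdan-18-yl 3-methylbut-2-enoate (CNP0199440.1)
Conditions: PhMe, 80 °C
Reagents that add atoms: none
Why: Thermal ring-opening acylation by Meldrum's acid with loss of acetone gives the malonic half ester directly at the unhindered primary 15-OH, the tertiary 8-OH being too hindered to react.

Compound list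
1 | (2E,6E)-farnesyl bromide | BrC/C=C(\C)CC/C=C(\C)CCC=C(C)C | starting material
2 | tert-butyl acetate | CC(=O)OC(C)(C)C | starting material
3 | tert-butyl (4E,8E)-5,9,13-trimethyltetradeca-4,8,12-trienoate | CC(C)(C)OC(=O)CC/C=C(\C)CC/C=C(\C)CCC=C(C)C | intermediate
4 | tert-butyl (4E,8E,12E)-14-hydroxy-5,9,13-trimethyltetradeca-4,8,12-trienoate | CC(C)(C)OC(=O)CC/C=C(\C)CC/C=C(\C)CC/C=C(\C)CO | intermediate
5 | tert-butyl (4E,8E)-11-[(2R,3R)-3-(hydroxymethyl)-3-methyloxiran-2-yl]-5,9-dimethylundeca-4,8-dienoate | CC(C)(C)OC(=O)CC/C=C(\C)CC/C=C(\C)CC[C@H]1O[C@]1(C)CO | intermediate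
6 | ent-3,18-dihydroxy-14,15,16-trinorlabdan-13,8-olide, (3R,4S,5S,8S,9S,10R) | OC[C@@]1(C)[C@H](O)CC[C@]2(C)[C@@H]1CC[C@]3(C)OC(=O)CC[C@@H]23 | intermediate
7 | cyclic 3,18-thionocarbonate of 6 | S=C1OC[C@@]2(C)[C@H](O1)CC[C@]3(C)[C@@H]2CC[C@]4(C)OC(=O)CC[C@@H]34 | intermediate
8 | S-tributylstannyl thiocarbonate on O18 of the 3-deoxy δ-lactone | CCCC[Sn](CCCC)(CCCC)SC(=O)OC[C@@]1(C)CCC[C@]2(C)[C@@H]1CC[C@]3(C)OC(=O)CC[C@@H]23 | intermediate (not isolated)
9 | (4S,5S,8S,9S,10R)-8,18-dihydroxy-14,15,16-trinorlabdan-13-oic acid | OC[C@@]1(C)CCC[C@]2(C)[C@@H]1CC[C@](C)(O)[C@H]2CCC(=O)O | intermediate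
10 | (4S,5S,8S,9S,10R)-13,14,15,16-tetranorlabd-11-ene-8,18-diol | OC[C@@]1(C)CCC[C@]2(C)[C@@H]1CC[C@](C)(O)[C@H]2C=C | intermediate
11 | 3-methylbut-2-enoic acid (senecioic acid) | CC(C)=CC(=O)O | starting material
12 | (4S,5S,8S,9S,10R)-8-hydroxy-13,14,15,16-tetranorlabd-11-en-18-yl 3-methylbut-2-enoate | CC(C)=CC(=O)OC[C@@]1(C)CCC[C@]2(C)[C@@H]1CC[C@](C)(O)[C@H]2C=C | intermediate
13 | but-2-yn-1-ol | CC#CCO | starting material
14 | (Z)-but-2-en-1-ol | C/C=C\CO | intermediate
15 | (Z)-1-chlorobut-2-ene | C/C=C\CCl | intermediate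
16 | B-alkyl-9-BBN of 12 (boron on C12) | CC(C)=CC(=O)OC[C@@]1(C)CCC[C@]2(C)[C@@H]1CC[C@](C)(O)[C@H]2CCB1C2CCCC1CCC2 | intermediate (not isolated)
17 | (4S,5S,8S,9S,10R,13S)-8-hydroxylabd-14-en-18-yl 3-methylbut-2-enoate | CC(C)=CC(=O)OC[C@@]1(C)CCC[C@]2(C)[C@@H]1CC[C@](C)(O)[C@H]2CC[C@H](C)C=C | intermediate
18 | B-alkyl-9-BBN of 17 (boron on C15) | CC(C)=CC(=O)OC[C@@]1(C)CCC[C@]2(C)[C@@H]1CC[C@](C)(O)[C@H]2CC[C@H](C)CCB1C2CCCC1CCC2 | intermediate (not isolated)
19 | (4S,5S,8S,9S,10R,13S)-8,15-dihydroxylabdan-18-yl 3-methylbut-2-enoate | CC(C)=CC(=O)OC[C@@]1(C)CCC[C@]2(C)[C@@H]1CC[C@](C)(O)[C@H]2CC[C@H](C)CCO | intermediate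
20 | Meldrum's acid | CC1(C)OC(=O)CC(=O)O1 | starting material
21 | (4S,5S,8S,9S,10R,13S)-15-[(carboxyacetyl)oxy]-8-hydroxylabdan-18-yl 3-methylbut-2-enoate | CC(C)=CC(=O)OC[C@@]1(C)CCC[C@]2(C)[C@@H]1CC[C@](C)(O)[C@H]2CC[C@H](C)CCOC(=O)CC(=O)O | target

Total step count: 13 (11 in the main line, 2 for the allylic chloride).
Longest linear sequence: 11 steps (steps 1–8, then 11–13).

Steps most likely to fail

Step 4. The free 18-hydroxyl (as its aluminium alkoxide) may divert the Lewis acid into chelate-directed chloride delivery at C3 or a hydride shift to the 3-ketone, or the cascade may stop after ring A by proton loss at C10. The fallback sets out from 5 and returns at 6 with the hydroxyl masked, so that the epoxide is the only Lewis-basic trigger. TBDPSCl and imidazole in DMF should give tert-butyl (4E,8E)-11-[(2R,3R)-3-[(tert-butyldiphenylsilyloxy)methyl]-3-methyloxiran-2-yl]-5,9-dimethylundeca-4,8-dienoate F1. Cyclization of this protected epoxide with MeAlCl2 in CH2Cl2 at −78 °C should give the 18-O-TBDPS ether of 6 F2, and TBAF in THF should then release 6.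

Step 11. Enantioface discrimination may be poor with the small methyl γ-substituent, α-substitution may give the linear product, or the free 8-OH may quench the borate or alkylcopper. The fallback sets out from 16 (made from 12 as in step 11) and returns at 19, so step 12 is bypassed. Red-Al and then I2 convert 13 into (Z)-3-iodobut-2-en-1-ol F3. A B-alkyl Suzuki–Miyaura coupling of 16 with F3 (Pd(dppf)Cl2, AsPh3, Cs2CO3, DMF/THF/H2O, rt) still forms C12–C13 and should give (13Z)-8,15-dihydroxylabd-13-en-18-yl 3-methylbut-2-enoate F4. Hydroxyl-directed asymmetric hydrogenation of this nerol-type allylic alcohol with Ru(OAc)2[(S)-BINAP] and H2 in MeOH should set (13S) and give 19; the senecioate alkene has no directing hydroxyl and should not be reduced.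

Step 7. The δ-hydroxy acid may relactonize before it is oxidised, or cobalt hydride may move the new terminal alkene towards the ring. The fallback sets out from 7 and returns at 10 without a free acid. Bu3SnH/AIBN (via 8) followed by a neutral KF work-up, without LiOH, should give (4S,5S,8S,9S,10R)-18-hydroxy-14,15,16-trinorlabdan-13,8-olide F5. DIBAL-H in CH2Cl2 at −78 °C should give the lactol (13-hydroxy-8,13-epoxide) F6. Rhodium-catalysed transfer dehydroformylation of its open hydroxy-aldehyde form ([Rh(cod)OMe]2, Xantphos, 3-methoxybenzoic acid, norbornadiene, THF, 60 °C) should then give 10.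

Further compounds
F1 | step 4 | tert-butyl (4E,8E)-11-[(2R,3R)-3-[(tert-butyldiphenylsilyloxy)methyl]-3-methyloxiran-2-yl]-5,9-dimethylundeca-4,8-dienoate | CC(C)(C)OC(=O)CC/C=C(\C)CC/C=C(\C)CC[C@H]1O[C@]1(C)CO[Si](c1ccccc1)(c1ccccc1)C(C)(C)C
F2 | step 4 | 18-O-tert-butyldiphenylsilyl ether of 6 | CC(C)(C)[Si](OC[C@@]1(C)[C@H](O)CC[C@]2(C)[C@@H]1CC[C@]3(C)OC(=O)CC[C@@H]23)(c1ccccc1)c1ccccc1
F3 | step 11 | (Z)-3-iodobut-2-en-1-ol | C/C(I)=C/CO
F4 | step 11 | (13Z)-8,15-dihydroxylabd-13-en-18-yl 3-methylbut-2-enoate, (4S,5S,8S,9S,10R) | CC(C)=CC(=O)OC[C@@]1(C)CCC[C@]2(C)[C@@H]1CC[C@](C)(O)[C@H]2CC/C(C)=C\CO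
F5 | step 7 | (4S,5S,8S,9S,10R)-18-hydroxy-14,15,16-trinorlabdan-13,8-olide | OC[C@@]1(C)CCC[C@]2(C)[C@@H]1CC[C@]3(C)OC(=O)CC[C@@H]23
F6 | step 7 | lactol of F5 (13-hydroxy-8,13-epoxy-14,15,16-trinorlabdan-18-ol) | OC[C@@]1(C)CCC[C@]2(C)[C@@H]1CC[C@]3(C)OC(O)CC[C@@H]23
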